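In a closed flask the substrate charged is conserved: what is neither substrate nor mono adduct has gone elsewhere, so the gap, charge minus substrate minus mono adduct, measures that other part.

| flask | substrate | coupling partner | remark | time |
|---|---|---|---|---|
| grey | 15 mM | 12 mM | run made earlier |  |
| amber | 20 mM | 12 mM | run made earlier |  |
| ash | 10 mM | 12.0 mM |  | 50 min |
| alder | 10 mM | 25.0 mM |  | 50 min |
| larch | 10 mM | 50.0 mM |  | 50 min |

* amount of mono adduct at the end, in percent of the substrate charged for ash, alder, larch, in this order
* how the row runs (falls all the way / rises all the way / falls, then rises / hardly changes / rises, then falls)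

- the numbers in the tables scatter by 1 percentage point (one standard deviation)
- "hardly changes" means that all values lie within two and a half points (for a concentration: within two and a half percent of the largest)
- a step back or a flat step of under half a point counts as no turn

| run | time / min | mono adduct / % | substrate / % |
|---|---|---|---|
| grey | 1.50 | 4.6 | 96.0 |
| grey | 5.00 | 8.2 | 90.4 |
| grey | 8.00 | 11.4 | 86.9 |
| grey | 12.0 | 15.7 | 76.9 |
| grey | 20.0 | 21.9 | 68.3 |
| grey | 25.0 | 24.1 | 64.0 |
| grey | 30.0 | 26.4 | 56.8 |
| amber | 2.50 | 4.6 | 96.7 |
| amber | 4.00 | 5.2 | 92.9 |
| amber | 6.00 | 9.9 | 87.9 |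
| amber | 8.00 | 13.2 | 85.0 |
| amber | 12.0 | 16.4 | 79.8 |
| amber | 20.0 | 21.2 | 68.2 |
| amber | 30.0 | 25.8 | 56.6 |

(readings scatter by 1 percentage point)

Take the last line of each table. At 30.0 min, grey holds 56.8% substrate and amber 56.6%, from charges of 15 mM and 20 mM, so within the scatter these readings show no dependence of the percentage left on the charge, as in an exponential decay with a time constant. Both runs were charged with 12 mM coupling partner, so their charges offer no comparison of how that time constant moves with partner.

The reckoning here assumes a rate proportional to [coupling partner], taken at its charge: a pseudo-first-order decay. The quantity to carry is then the partner rate constant, ln(charge/substrate left) divided by time and by [coupling partner]: 0.0262 L mol⁻¹ s⁻¹ from grey, and 0.0264 L mol⁻¹ s⁻¹ from amber. At 50 min the reckoning gives 39.0% substrate in ash, 14.0% in alder and 1.97% in larch.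

Now the mono adduct column. In grey the gap is 1.70% at 8.00 min and 16.8% at 30.0 min, ten times as large, while lost substrate grew 3.30-fold. Within the scatter, these two readings fit a gap that goes as the square of lost substrate. Stretching that correction beyond grey's range and to other partner charges gives a reckoned gap of 33.5% in ash, and reckoned mono adduct of 27.5%, 19.4% and 11.5%: a row that falls all the way.

The forecast differs, with 26%, 26% and 26%, a row that hardly changes, on the ground that “Both steps therefore look zero order in partner”.

The flask gives 34.6%, 39.4% and 24.5%: the row rises, then falls.

substrate + coupling partner → mono adduct + by-product (k = 0.0270 L mol⁻¹ s⁻¹); coupling partner + mono adduct → double product + by-product (k = 0.0160 L mol⁻¹ s⁻¹); coupling partner ⇌ dormant form (K = 0.200, k = 4.60 × 10⁻⁴ s⁻¹); substrate + by-product → side product (k = 0.0460 L mol⁻¹ s⁻¹) Ash ends with a gap of 25.7%, less than the reckoned 33.5%, and it holds 17.8% side product and 7.88% double product. Carried to larch at 25.0 min, the constant 0.0262 L mol⁻¹ s⁻¹ gives 14.0% substrate left, and larch holds 14.5%.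

All runs are calculated for an exercise, and the scatter is random.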